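Ring A is treated as a masked cyclohexanone, so the hindered diaryl ether bond (O–C6 of ring A) is made by SN2 alkylation of a ring B phenoxide with 2-chlorocyclohexanone instead of an aryl C–O coupling. The key step then turns the racemic 2-aryloxycyclohexanone, whose ring B is already dibrominated and mesylate-masked, into the 2-aryloxy-4,6-dibromophenol in one flask: Br2 dehydrogenates the ring and brominates the new phenol. It exploits that ring A carries oxygen at C1 with Br at the ortho carbon C2 and the para carbon C4 and the aryloxy group at the other ortho carbon C6, the pattern a fresh phenolic OH imposes.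

Key step: step 4

Assumption: ring A is numbered C1 (OMe), C2 (Br), C4 (Br), C6 (O-aryl); compounds 4, 5 and 6 are used as racemates because the only stereocentre of 6 is destroyed in step 4.

Step 1
Reactants: 1 catechol
Product: 2 2-hydroxyphenyl methanesulfonate
Conditions: MsCl (1.0 equiv), Et3N (1.1 equiv), catechol (3 equiv), THF, -10 to 0 °C, N2; dilute HCl and water washes remove the excess diol
Reagents that add atoms: methanesulfonyl chloride, CS(=O)(=O)Cl
Why: O-sulfonylation of a phenol, where the large excess of the cheap, water-soluble diol should keep double mesylation low, and the mesylate both masks the future ring B hydroxyl and deactivates that ring.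

Step 2
Reactants: 2 2-hydroxyphenyl methanesulfonate
Product: 3 3,5-dibromo-2-hydroxyphenyl methanesulfonate
Conditions: Br2 (2.1 equiv), NaOAc (2.2 equiv), AcOH, 15-25 °C; aqueous Na2S2O3 quench
Reagents that add atoms: bromine, BrBr
Why: Electrophilic aromatic bromination directed by the free OH to its para and open ortho carbons, the mesyloxy group being too deactivating to compete, so that both Br atoms end up ortho and para to the future ether oxygen.

Step 3
Reactants: 3 3,5-dibromo-2-hydroxyphenyl methanesulfonate; 4 2-chlorocyclohexanone (1.5 equiv)
Product: 6 racemic 2-[2,4-dibromo-6-(methanesulfonyloxy)phenoxy]cyclohexan-1-one, via 2-iodocyclohexanone 5 (not isolated)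
Conditions: K2CO3 (2 equiv), KI (0.2 equiv), DMF, 55 °C
Reagents that add atoms: none
Why: Williamson ether synthesis with Finkelstein activation, in which the carbonyl-activated secondary halide should undergo SN2 substitution even with a di-ortho-substituted, weakly basic phenoxide, while the aryl mesylate is inert to K2CO3; the new stereocentre is formed as the racemate.

Step 4
Reactants: 6 racemic 2-[2,4-dibromo-6-(methanesulfonyloxy)phenoxy]cyclohexan-1-one
Product: 8 3,5-dibromo-2-(3,5-dibromo-2-hydroxyphenoxy)phenyl methanesulfonate, via 2-aryloxyphenol 7 (not isolated)
Conditions: Br2 (4.2 equiv, added dropwise), NaOAc (6.5 equiv), AcOH, 20 °C then 70 °C; aqueous NaHSO3 quench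
Reagents that add atoms: bromine, BrBr
Why: Proposed new method: enolisation of ketone 6 and alpha-bromination, loss of HBr to an aryloxy enone, a second bromination and dehydrobromination cycle and tautomerisation of the resulting dienone should give the 2-aryloxyphenol 7, which, as the most electron-rich species present, takes the remaining two equivalents of Br2 at its open ortho and para carbons (C2 and C4 of ring A). The closest known reaction types are the halogen-mediated dehydrogenative aromatisation of 2-substituted cyclohexanones to phenols and the ortho/para bromination of phenols with Br2 in buffered acetic acid; combining them on an alpha-aryloxy ketone is the untested part. No ring is closed, ring A is only aromatised, and the single stereocentre of 6 is erased, so no stereocontrol is required. The step needs Br at C2 and C4 of ring A only: the third OH-activated carbon, C6, carries the aryloxy group, and ring B is inert because its carbons ortho and para to the ether oxygen are already brominated and the mesylate deactivates the rest. The site of the first alpha-bromination does not matter, since both alpha-carbons lead to the same phenol, and the blocked ortho positions of ring B exclude acid-promoted cyclodehydration to a benzofuran. The NaOAc buffer keeps free HBr low, so the alpha-aryloxy C–O bond and the mesylate should survive.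

Step 5
Reactants: 8 3,5-dibromo-2-(3,5-dibromo-2-hydroxyphenoxy)phenyl methanesulfonate; 9 iodomethane (3 equiv)
Product: 10 3,5-dibromo-2-(3,5-dibromo-2-methoxyphenoxy)phenyl methanesulfonate
Conditions: MeI, K2CO3 (2 equiv), DMF, 25-40 °C
Reagents that add atoms: iodomethane (compound 9), CI
Why: Williamson O-methylation, in which the acidic, flanked ring A phenoxide should still react cleanly with the small electrophile MeI, and the ring B oxygen cannot be methylated because it is held as the mesylate.

Step 6
Reactants: 10 3,5-dibromo-2-(3,5-dibromo-2-methoxyphenoxy)phenyl methanesulfonate
Product: 11 3,5-dibromo-2-(3,5-dibromo-2-methoxyphenoxy)phenol (target CNP0332008.0)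
Conditions: NaOH (2 M aq, 5 equiv), MeOH/THF, 55 °C; then 1 M HCl
Reagents that add atoms: none
Why: Saponification of an aryl sulfonate by hydroxide attack at sulfur should release the ring B phenoxide without touching the methyl ether, the diaryl ether or the unactivated aryl bromides, and acidification gives the free phenol.

Compound list
1 | catechol (benzene-1,2-diol) | Oc1ccccc1O | starting material
2 | 2-hydroxyphenyl methanesulfonate | CS(=O)(=O)Oc1ccccc1O | intermediate
3 | 3,5-dibromo-2-hydroxyphenyl methanesulfonate | CS(=O)(=O)Oc1cc(Br)cc(Br)c1O | intermediate
4 | 2-chlorocyclohexanone (racemic) | O=C1CCCCC1Cl | starting material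
5 | 2-iodocyclohexanone (racemic, formed in the flask) | O=C1CCCCC1I | intermediate
6 | 2-[2,4-dibromo-6-(methanesulfonyloxy)phenoxy]cyclohexan-1-one (racemic) | CS(=O)(=O)Oc1cc(Br)cc(Br)c1OC1CCCCC1=O | intermediate
7 | 3,5-dibromo-2-(2-hydroxyphenoxy)phenyl methanesulfonate (formed in the flask) | CS(=O)(=O)Oc1cc(Br)cc(Br)c1Oc1ccccc1O | intermediate
8 | 3,5-dibromo-2-(3,5-dibromo-2-hydroxyphenoxy)phenyl methanesulfonate | CS(=O)(=O)Oc1cc(Br)cc(Br)c1Oc1cc(Br)cc(Br)c1O | intermediate
9 | iodomethane | CI | starting material
10 | 3,5-dibromo-2-(3,5-dibromo-2-methoxyphenoxy)phenyl methanesulfonate | CS(=O)(=O)Oc1cc(Br)cc(Br)c1Oc1cc(Br)cc(Br)c1OC | intermediate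
11 | 3,5-dibromo-2-(3,5-dibromo-2-methoxyphenoxy)phenol (CNP0332008.0) | COc1c(Br)cc(Br)cc1Oc1c(O)cc(Br)cc1Br | target

Total step count: 6. Longest linear sequence: 6 steps (1 to 11).

Steps most likely to fail

Step 4. The dehydrobrominations may stall at alpha-bromo ketones, acetate may substitute an alpha-bromide, or the aryloxide may be expelled before aromatisation is complete. The fallback separates the two events with known chemistry. It sets out from 6, which is dehydrogenated with catalytic iodine (I2) in DMSO at about 90 °C, DMSO serving as the terminal oxidant in the iodine-catalysed aromatisation of 2-substituted cyclohexanones. This should give 3,5-dibromo-2-(2-hydroxyphenoxy)phenyl methanesulfonate 7 as an isolated compound. Ordinary phenol bromination of 7 (Br2, 2.1 equiv, NaOAc, AcOH, 20 °C) at the ortho and para carbons of ring A then returns to the route at 8. The detour creates no compound outside the list (F0).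

Step 3. The flanked, weakly nucleophilic phenoxide may react too slowly, so that the alpha-halo ketone is lost to base-mediated self-condensation or Favorskii-type pathways. The fallback sets out from 3 and replaces the electrophile by base-stable cyclohexene oxide (3 equiv, K2CO3 0.3 equiv, DMF, 90 °C). Anti opening of the epoxide should give racemic trans-2-[2,4-dibromo-6-(methanesulfonyloxy)phenoxy]cyclohexan-1-ol F1. Oxidation of F1 with Dess–Martin periodinane (CH2Cl2, 20 °C) comes back to the route at 6.

Step 1. Over-sulfonylation may consume the reagent, giving a statistical mixture from which the mono-ester is recovered poorly. The fallback sets out from 1 and mesylates both hydroxyls on purpose (MsCl 2.4 equiv, Et3N, CH2Cl2, 0 °C) to give benzene-1,2-diyl dimethanesulfonate F2. Partial saponification of F2 with KOH (2.1 equiv, aqueous MeOH/THF, 20 °C) and acidification returns to the route at 2. The second sulfonate should be retained because, after the first cleavage, the leaving group would be a catechol dianion.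

Further compounds
F0 | step 4 | none | none
F1 | step 3 | racemic trans-2-[2,4-dibromo-6-(methanesulfonyloxy)phenoxy]cyclohexan-1-ol (one enantiomer drawn) | O[C@@H]1CCCC[C@H]1Oc1c(Br)cc(Br)cc1OS(C)(=O)=O
F2 | step 1 | benzene-1,2-diyl dimethanesulfonate | CS(=O)(=O)Oc1ccccc1OS(C)(=O)=O
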